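What will [X] and [Q] be in alder at 12 min?

| flask | G | remark | time |
|---|---|---|---|
| alder | 31 mM | the very flask that is asked about, followed so far |  |
| cedar | 46 mM | run made earlier |  |
| flask | 31 mM |  | 12 min |

alder run (percent of the G charged)

| time / s | X / % | Q / % |
|---|---|---|
| 15.0 | 0 | 1.9 |
| 30.0 | 0 | 5.3 |
| 40.0 | 1.6 | 4.8 |
| 60.0 | 1.6 | 6.4 |

cedar run (percent of the G charged)

| time / min | X / % | Q / % |
|---|---|---|
| 0.667 | 1.5 | 3.5 |
| 1.50 | 1.9 | 6.4 |
| 3.00 | 5.3 | 9.2 |
| 5.00 | 11.0 | 11.7 |

(scatter of a reading: 1 percentage point)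

1. concentration of X at 12 min, in mM
2. concentration of Q at 12 min, in mM

- as a solid, counted per litre of solution: G
- what was read earlier has a scatter of 1 percentage point, one standard deviation
- what may be going on: Q <-> D; Q <-> X; D -> E; D <-> L; L -> Z; G <-> Q; X <-> J
- at the start none of G is in solution
- Q means what is dissolved; the solid is not counted in it

I built the flask up one process at a time. First came the feed. I counted Q plus X as dissolved and froze its mean rate up to cedar's last reading:

feed = 2.09 mM min⁻¹

Alder, with less solid, averaged 2.48 mM min⁻¹ up to 60.0 s, and cedar averaged 2.55 mM min⁻¹ up to 1.50 min, so I left the amount of G out. With the feed by itself, all of it stays as Q: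

[Q] = feed × time = 25.1 mM

That is less than the charge of 31 mM, so I kept solid present. Then I added Q to X. Cedar's last X over the area under its Q curve gave a first-order drain:

drain = 0.290 min⁻¹

Its half-life, 2.39 min, is short against 12 min, so Q levels off near 7.19 mM. I call this the holding level, feed divided by drain, a quasi-steady state.

[Q] = holding level × (1 − exp(−drain × time)) = 6.97 mM

[X] = 25.1 mM − 6.97 mM = 18.1 mM

Last came the rest: D, J and the way back from X. I could not size them from these readings, so I took my [X] as high.

The forecast gave [X] 10.5 mM (7 mM to 14 mM) and [Q] 4.2 mM (2.5 mM to 6 mM): “Q should be near a plateau or gently falling by then.” My [Q] lay above its range, and so did my [X].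

Alder gave [X] 11.2 mM and [Q] 7.35 mM.

    Q ⇌ D (K = 16.5, k = 0.0281 min⁻¹)
    Q ⇌ X (K = 2.69, k = 0.345 min⁻¹)
    D → E (k = 0.0775 min⁻¹)
    D ⇌ L (K = 1.21, k = 0.0282 min⁻¹)
    L → Z (k = 0.862 min⁻¹)
    G ⇌ Q, rate k6*(cs6 - [Q]) while solid is left; crystals form when [Q] > cs6 (solubility = 14.0 mM, k = 0.222 min⁻¹)
    X ⇌ J (K = 31.6, k = 0.0367 min⁻¹)

The forecast's [X] held, its [Q] was low by a factor of 1.75, and my [X] was high by 6.90 mM. In alder at 5.04 min, the half-life of Q by the forward step to X alone was 2.0 min, short against 12 min, while Q was made 1.26 times faster than it was used up, each step taken net. In alder [Q] stayed within a tenth of 7.35 mM from 8.36 min to 19.7 min, beside my holding level of 7.19 mM. The same flask read at 20 min held [Q] 6.47 mM, 0.900 of the holding level, with G at 0%.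

All runs stem from a simulated flask from invented constants; scatter was added.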